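**Retrosynthetic overview**

1. Target ⇐ phenol deacetylation and α‑face epoxidation of C8=C9 ⇐ trans‑fused bicyclic ester ⇐ C3–C4 bond: samarium Barbier closure of the cyclopentane, a 2‑iodoethyl arm on C1 adding to the C4 isopropyl ketone of a monocyclic cycloheptene.
2. Enabling feature: C4 is a tertiary carbinol exocyclic to the seven‑membered ring (a latent ketone on C5). C5 lies between quaternary C1, which carries the arm, and C6–O, which is β to the carbonyl; arm and acyl group are trans on the ring, so closure gives the trans‑fused five–seven system.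
3. Cycloheptene ⇐ ring‑closing metathesis (C8=C9) of an acyclic triene; its C1/C5/C6 triad ⇐ dianionic Ireland–Claisen rearrangement (C1–C5 bond) and hydroxyl‑directed 1,3‑anti reduction (C6).
4. Both are steered by a C4 carbinol from asymmetric hydrogenation; this relay stereocentre is then oxidised away and rebuilt, now tetrasubstituted, in the key step.
5. Ring order: seven‑membered ring (step 9), five‑membered ring (step 14), oxirane (step 15).

Key step: step 14

Remark: daucane numbering is used in the text (C1 methyl‑bearing ring‑fusion carbon, C2/C3 cyclopentane CH2, C4 carbinol carbon, C5 ring‑fusion CH, C6 ester carbon, C7 CH2, C8/C9 oxirane carbons, C10 CH2). The target is read as 1R,4R,5S,6R,8R,9S: trans‑fused, with 1‑CH3, 4‑OH and the 6‑ester on one face (β) and the oxirane oxygen on the other (α).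

**Route**

Step 1
Reactants: 1 but-2-yn-1-ol
Product: 3 (2Z)-3-iodobut-2-en-1-ol, via cyclic sodium alkenylaluminate 2 (not isolated)
Conditions: NaAlH2(OCH2CH2OMe)2 (Red-Al), THF, 0 °C to rt; then I2, THF, −78 to 0 °C
Reagents that add atoms: sodium bis(2-methoxyethoxy)aluminium dihydride, [Na+].[AlH2-](OCCOC)OCCOC (aluminium and alkoxy ligands of 2 only); iodine, II
Why: Alkoxide‑directed trans‑hydroalumination of the propargylic alcohol followed by iodinolysis of the C–Al bond with retention should give the Z trisubstituted vinyl iodide.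

Step 2
Reactants: 3 (2Z)-3-iodobut-2-en-1-ol; 4 allyltributylstannane
Product: 5 (2Z)-3-methylhexa-2,5-dien-1-ol
Conditions: Pd(PPh3)4 (cat.), CuI (cat.), DMF, 45 °C
Reagents that add atoms: none
Why: Stille cross‑coupling proceeds with retention of olefin geometry, so the allyl arm should end cis to CH2OH in the skipped diene.

Step 3
Reactants: 6 methyl 4-methyl-3-oxopentanoate
Product: 7 methyl (3S)-3-hydroxy-4-methylpentanoate
Conditions: H2 (50 atm), RuCl2[(R)-BINAP] (cat.), MeOH, 50 °C
Reagents that add atoms: none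
Why: Noyori asymmetric hydrogenation of a β‑keto ester; the (R)-BINAP complex, which gives (R)-3-hydroxybutanoate from acetoacetate, should deliver hydride in the same spatial sense here, named S because isopropyl outranks CH2CO2Me.

Step 4
Reactants: 7 methyl (3S)-3-hydroxy-4-methylpentanoate; 5 (2Z)-3-methylhexa-2,5-dien-1-ol
Product: 8 (2Z)-3-methylhexa-2,5-dien-1-yl (3S)-3-hydroxy-4-methylpentanoate
Conditions: (ClBu2Sn)2O (cat.), toluene, reflux, 4 Å molecular sieves
Reagents that add atoms: none
Why: Distannoxane‑catalysed transesterification under neutral conditions should exchange methanol for the allylic alcohol without touching the carbinol or the olefin geometry.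

Step 5
Reactants: 8 (2Z)-3-methylhexa-2,5-dien-1-yl (3S)-3-hydroxy-4-methylpentanoate
Product: 10 (2R,3S)-3-ethenyl-2-[(1R)-1-hydroxy-2-methylpropyl]-3-methylhex-5-enoic acid, via dilithium alkoxide enolate 9 (not isolated)
Conditions: LDA (2.3 equiv), THF, −78 °C; then warm to 50 °C; aq. HCl work-up
Reagents that add atoms: lithium diisopropylamide, [Li+].CC(C)[N-]C(C)C (lithium of 9 only)
Why: Dianionic Ireland–Claisen [3,3]-sigmatropic rearrangement; the lithium‑chelated enolate (enolate oxygen cis to C4) should react through a chair on the face anti to the isopropyl group, which fixes C5, while the Z olefin places the allyl arm axial and so fixes quaternary C1.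

Step 6
Reactants: 10 (2R,3S)-3-ethenyl-2-[(1R)-1-hydroxy-2-methylpropyl]-3-methylhex-5-enoic acid
Product: 11 (2R,3S)-3-ethenyl-2-[(1R)-1-hydroxy-2-methylpropyl]-N-methoxy-N,3-dimethylhex-5-enamide
Conditions: MeNHOMe·HCl, EDC·HCl, HOBt, N-methylmorpholine, CH2Cl2, 0 °C to rt
Reagents that add atoms: N,O-dimethylhydroxylamine hydrochloride, CNOC.Cl
Why: Carbodiimide amide coupling to the Weinreb amide; no stereocentre is touched.

Step 7
Reactants: 11 (2R,3S)-3-ethenyl-2-[(1R)-1-hydroxy-2-methylpropyl]-N-methoxy-N,3-dimethylhex-5-enamide; 12 2-methylallylmagnesium chloride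
Product: 13 (5R,6S)-6-ethenyl-5-[(1R)-1-hydroxy-2-methylpropyl]-2,6-dimethylnona-1,8-dien-4-one
Conditions: 12 (3.5 equiv), THF, −78 to 0 °C; aq. NH4Cl
Reagents that add atoms: none
Why: Weinreb ketone synthesis; the chelated tetrahedral adduct should stop at mono‑addition and collapse only on mildly acidic work‑up, which keeps the β,γ‑olefin out of conjugation.

Step 8
Reactants: 13 (5R,6S)-6-ethenyl-5-[(1R)-1-hydroxy-2-methylpropyl]-2,6-dimethylnona-1,8-dien-4-one
Product: 14 (4R,5S,6S)-6-ethenyl-5-[(1R)-1-hydroxy-2-methylpropyl]-2,6-dimethylnona-1,8-dien-4-ol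
Conditions: Me4NBH(OAc)3, MeCN/AcOH, −35 °C
Reagents that add atoms: none
Why: Evans–Saksena hydroxyl‑directed reduction; intramolecular hydride delivery from the boron bound to the C4 oxygen, through a chair with the isopropyl group and the C1 substituent both equatorial, should give the 1,3‑anti diol and thereby set C6.

Step 9
Reactants: 14 (4R,5S,6S)-6-ethenyl-5-[(1R)-1-hydroxy-2-methylpropyl]-2,6-dimethylnona-1,8-dien-4-ol
Product: 15 (1R,6S,7S)-6-ethenyl-7-[(1R)-1-hydroxy-2-methylpropyl]-3,6-dimethylcyclohept-3-en-1-ol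
Conditions: RuCl2(=CHPh)(PCy3)(H2IMes) (second-generation Grubbs catalyst, cat.), CH2Cl2, high dilution, 40 °C
Reagents that add atoms: none
Why: Ring‑closing metathesis; the catalyst should initiate at the unhindered allyl group and close onto the 1,1‑disubstituted olefin to the trisubstituted cycloheptene, the vinyl group on the quaternary carbon being too hindered to initiate.

Step 10
Reactants: 15 (1R,6S,7S)-6-ethenyl-7-[(1R)-1-hydroxy-2-methylpropyl]-3,6-dimethylcyclohept-3-en-1-ol
Product: 17 (1R,6S,7S)-6-(2-hydroxyethyl)-7-[(1R)-1-hydroxy-2-methylpropyl]-3,6-dimethylcyclohept-3-en-1-ol, via B-alkyl-9-BBN bis(borinate) 16 (not isolated)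
Conditions: 9-BBN (excess), THF, 0 to 50 °C; then aq. NaOH, H2O2, 0 °C
Reagents that add atoms: 9-borabicyclo[3.3.1]nonane, B1C2CCCC1CCC2 (boron groups of 16 only); hydrogen peroxide, OO
Why: Anti‑Markovnikov hydroboration–oxidation; 9-BBN should take the monosubstituted vinyl group and leave the trisubstituted ring olefin.

Step 11
Reactants: 17 (1R,6S,7S)-6-(2-hydroxyethyl)-7-[(1R)-1-hydroxy-2-methylpropyl]-3,6-dimethylcyclohept-3-en-1-ol
Product: 18 (1R,6S,7S)-7-[(1R)-1-hydroxy-2-methylpropyl]-6-(2-iodoethyl)-3,6-dimethylcyclohept-3-en-1-ol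
Conditions: I2, PPh3, imidazole, CH2Cl2, 0 °C
Reagents that add atoms: iodine, II
Why: Appel iodination should convert only the primary hydroxyl, the two hindered secondary ones reacting far more slowly.

Step 12
Reactants: 18 (1R,6S,7S)-7-[(1R)-1-hydroxy-2-methylpropyl]-6-(2-iodoethyl)-3,6-dimethylcyclohept-3-en-1-ol; 19 4-acetoxybenzoyl chloride
Product: 20 (1R,6S,7R)-7-[(1R)-1-hydroxy-2-methylpropyl]-6-(2-iodoethyl)-3,6-dimethylcyclohept-3-en-1-yl 4-acetoxybenzoate
Conditions: 19 (1.1 equiv), pyridine, CH2Cl2, −20 to 0 °C (no DMAP)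
Reagents that add atoms: none
Why: Site‑selective O‑acylation; the ring carbinol at C6 has one unbranched neighbour, whereas the C4 hydroxyl is flanked by two branched carbons (isopropyl and C5) and should stay free.

Step 13
Reactants: 20 (1R,6S,7R)-7-[(1R)-1-hydroxy-2-methylpropyl]-6-(2-iodoethyl)-3,6-dimethylcyclohept-3-en-1-yl 4-acetoxybenzoate
Product: 21 (1R,6S,7S)-6-(2-iodoethyl)-3,6-dimethyl-7-(2-methylpropanoyl)cyclohept-3-en-1-yl 4-acetoxybenzoate
Conditions: Dess–Martin periodinane, NaHCO3, CH2Cl2, 0 °C to rt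
Reagents that add atoms: none
Why: Dess–Martin oxidation of the hindered relay carbinol to the isopropyl ketone under buffered, non‑basic conditions should spare C5 and the β‑acyloxy group (no E1cB elimination).

Step 14
Reactants: 21 (1R,6S,7S)-6-(2-iodoethyl)-3,6-dimethyl-7-(2-methylpropanoyl)cyclohept-3-en-1-yl 4-acetoxybenzoate
Product: 23 (3R,3aS,4R,8aR)-3-hydroxy-6,8a-dimethyl-3-(propan-2-yl)-1,2,3,3a,4,5,8,8a-octahydroazulen-4-yl 4-acetoxybenzoate, via alkylsamarium diiodide 22 (not isolated)
Conditions: SmI2 (2.5 equiv), Fe(PhCOCHCOPh)3 (cat.), THF, −78 °C to rt; aq. NH4Cl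
Reagents that add atoms: samarium diiodide, I[Sm]I (samarium and iodine of 22 only)
Why: Two single‑electron transfers from divalent samarium turn the primary C3–I bond, through the radical, into the alkylsamarium 22 (trivalent samarium), which adds to the C4 ketone on the neighbouring ring carbon in a 5‑exo‑trig closure, forming the C3–C4 bond and the cyclopentane in one event. The closest known reaction type is the intramolecular samarium Barbier cyclisation of ω‑iodoalkyl ketones to cyclopentanols, including annulations onto rings and onto β‑oxygenated ketones. The trans ring fusion is inherited, because the iodoethyl arm on C1 and the acyl group on C5 are trans on the cycloheptene and C5 is not epimerised under these non‑basic conditions. The new stereocentre C4 is controlled by C5, C6 and the C1 methyl: in the closing ring the isopropyl group should take the face of H‑5, away from the vicinal C6 carbon and the angular methyl, and the oxygen the opposite face, where the samarium alkoxide can bridge to the C6 ester oxygen. The step needs C–I reduction and ketone addition to outrun ketyl formation and attack on the aryl ester and aryl acetate; HMPA‑free conditions and the five‑membered transition state should secure this.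

Step 15
Reactants: 23 (3R,3aS,4R,8aR)-3-hydroxy-6,8a-dimethyl-3-(propan-2-yl)-1,2,3,3a,4,5,8,8a-octahydroazulen-4-yl 4-acetoxybenzoate
Product: 24 (3R,3aS,4R,6R,7S,8aR)-6,7-epoxy-3-hydroxy-6,8a-dimethyl-3-(propan-2-yl)decahydroazulen-4-yl 4-acetoxybenzoate
Conditions: mCPBA, NaHCO3, CH2Cl2, 0 °C
Reagents that add atoms: mCPBA (3-chloroperoxybenzoic acid), OOC(=O)c1cccc(Cl)c1
Why: Prilezhaev epoxidation of the trisubstituted olefin should occur from the α‑face, the β‑face being screened by the angular methyl on C1 and the C6 ester, which flank the olefin.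

Step 16
Reactants: 24 (3R,3aS,4R,6R,7S,8aR)-6,7-epoxy-3-hydroxy-6,8a-dimethyl-3-(propan-2-yl)decahydroazulen-4-yl 4-acetoxybenzoate
Product: 25 (3R,3aS,4R,6R,7S,8aR)-6,7-epoxy-3-hydroxy-6,8a-dimethyl-3-(propan-2-yl)decahydroazulen-4-yl 4-hydroxybenzoate (target)
Conditions: K2CO3 (cat.), MeOH, 0 °C
Reagents that add atoms: none
Why: Base‑catalysed methanolysis (transesterification) of the phenyl acetate should be far faster than that of the hindered secondary benzoate, and the oxirane is inert to it.

**Compound list**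

1 | but-2-yn-1-ol | CC#CCO | starting material
2 | cyclic sodium alkenylaluminate (sodium 2,2-bis(2-methoxyethoxy)-3-methyl-2,5-dihydro-1,2-oxaluminol-2-uide) | [Na+].CC1=CCO[Al-]1(OCCOC)OCCOC | intermediate (not isolated)
3 | (2Z)-3-iodobut-2-en-1-ol | C/C(I)=C/CO | intermediate
4 | allyltributylstannane | C=CC[Sn](CCCC)(CCCC)CCCC | starting material
5 | (2Z)-3-methylhexa-2,5-dien-1-ol | C=CC/C(C)=C\CO | intermediate
6 | methyl 4-methyl-3-oxopentanoate | CC(C)C(=O)CC(=O)OC | starting material
7 | methyl (3S)-3-hydroxy-4-methylpentanoate | CC(C)[C@@H](O)CC(=O)OC | intermediate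
8 | (2Z)-3-methylhexa-2,5-dien-1-yl (3S)-3-hydroxy-4-methylpentanoate | CC(C)[C@@H](O)CC(=O)OC/C=C(\CC=C)C | intermediate
9 | dilithium alkoxide enolate of 8 (enolate oxygen cis to C4) | [Li+].[Li+].CC(C)[C@@H]([O-])/C=C(\[O-])OC/C=C(\CC=C)C | intermediate (not isolated)
10 | (2R,3S)-3-ethenyl-2-[(1R)-1-hydroxy-2-methylpropyl]-3-methylhex-5-enoic acid | CC(C)[C@@H](O)[C@H](C(=O)O)[C@@](C)(CC=C)C=C | intermediate
11 | (2R,3S)-3-ethenyl-2-[(1R)-1-hydroxy-2-methylpropyl]-N-methoxy-N,3-dimethylhex-5-enamide | CC(C)[C@@H](O)[C@H](C(=O)N(C)OC)[C@@](C)(CC=C)C=C | intermediate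
12 | 2-methylallylmagnesium chloride | CC(=C)C[Mg]Cl | starting material
13 | (5R,6S)-6-ethenyl-5-[(1R)-1-hydroxy-2-methylpropyl]-2,6-dimethylnona-1,8-dien-4-one | CC(C)[C@@H](O)[C@H](C(=O)CC(C)=C)[C@@](C)(CC=C)C=C | intermediate
14 | (4R,5S,6S)-6-ethenyl-5-[(1R)-1-hydroxy-2-methylpropyl]-2,6-dimethylnona-1,8-dien-4-ol | CC(C)[C@@H](O)[C@H]([C@H](O)CC(C)=C)[C@@](C)(CC=C)C=C | intermediate
15 | (1R,6S,7S)-6-ethenyl-7-[(1R)-1-hydroxy-2-methylpropyl]-3,6-dimethylcyclohept-3-en-1-ol | CC(C)[C@@H](O)[C@@H]1[C@H](O)CC(C)=CC[C@@]1(C)C=C | intermediate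
16 | hydroboration adduct of 15: B-alkyl-9-BBN at C3, both hydroxyls as 9-BBN borinates | CC(C)[C@@H](OB2C3CCCC2CCC3)[C@@H]1[C@H](OB2C3CCCC2CCC3)CC(C)=CC[C@@]1(C)CCB1C2CCCC1CCC2 | intermediate (not isolated)
17 | (1R,6S,7S)-6-(2-hydroxyethyl)-7-[(1R)-1-hydroxy-2-methylpropyl]-3,6-dimethylcyclohept-3-en-1-ol | CC(C)[C@@H](O)[C@@H]1[C@H](O)CC(C)=CC[C@@]1(C)CCO | intermediate
18 | (1R,6S,7S)-7-[(1R)-1-hydroxy-2-methylpropyl]-6-(2-iodoethyl)-3,6-dimethylcyclohept-3-en-1-ol | CC(C)[C@@H](O)[C@@H]1[C@H](O)CC(C)=CC[C@@]1(C)CCI | intermediate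
19 | 4-acetoxybenzoyl chloride | CC(=O)Oc1ccc(cc1)C(Cl)=O | starting material
20 | (1R,6S,7R)-7-[(1R)-1-hydroxy-2-methylpropyl]-6-(2-iodoethyl)-3,6-dimethylcyclohept-3-en-1-yl 4-acetoxybenzoate | CC(C)[C@@H](O)[C@@H]1[C@H](OC(=O)c2ccc(OC(C)=O)cc2)CC(C)=CC[C@@]1(C)CCI | intermediate
21 | (1R,6S,7S)-6-(2-iodoethyl)-3,6-dimethyl-7-(2-methylpropanoyl)cyclohept-3-en-1-yl 4-acetoxybenzoate | CC(C)C(=O)[C@@H]1[C@H](OC(=O)c2ccc(OC(C)=O)cc2)CC(C)=CC[C@@]1(C)CCI | intermediate
22 | alkylsamarium diiodide from 21 (C3–Sm, trivalent samarium) | CC(C)C(=O)[C@@H]1[C@H](OC(=O)c2ccc(OC(C)=O)cc2)CC(C)=CC[C@@]1(C)CC[Sm](I)I | intermediate (not isolated)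
23 | (3R,3aS,4R,8aR)-3-hydroxy-6,8a-dimethyl-3-(propan-2-yl)-1,2,3,3a,4,5,8,8a-octahydroazulen-4-yl 4-acetoxybenzoate | CC(C)[C@]1(O)CC[C@]2(C)CC=C(C)C[C@@H](OC(=O)c3ccc(OC(C)=O)cc3)[C@H]21 | intermediate
24 | (3R,3aS,4R,6R,7S,8aR)-6,7-epoxy-3-hydroxy-6,8a-dimethyl-3-(propan-2-yl)decahydroazulen-4-yl 4-acetoxybenzoate | CC(C)[C@]1(O)CC[C@]2(C)C[C@@H]3O[C@]3(C)C[C@@H](OC(=O)c3ccc(OC(C)=O)cc3)[C@H]21 | intermediate
25 | (3R,3aS,4R,6R,7S,8aR)-6,7-epoxy-3-hydroxy-6,8a-dimethyl-3-(propan-2-yl)decahydroazulen-4-yl 4-hydroxybenzoate, i.e. (1R,4R,5S,6R,8R,9S)-8,9-epoxy-4-hydroxydaucan-6-yl 4-hydroxybenzoate | CC(C)[C@]1(O)CC[C@]2(C)C[C@@H]3O[C@]3(C)C[C@@H](OC(=O)c3ccc(O)cc3)[C@H]21 | target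

**Step count and risks**

Total step count: 16. Longest linear sequence: 15 steps (steps 1, 2 and 4–16, from but-2-yn-1-ol).

Steps most likely to fail:

Step 5. Forming the congested C1–C5 bond may be slow, so retro‑aldol cleavage of the alkoxide enolate or leakage through non‑chelated transition states could erode the C5/C1 control. The fallback sets out from 8 and replaces substrate chelation by reagent control. The carbinol is silylated (TESCl, imidazole, CH2Cl2) to the silyl‑protected ester F1. The rearrangement is then run as the chiral bromoborane‑controlled enolate Claisen: that enantiomer of 2-bromo-4,5-diphenyl-1,3-bis(4-methylphenylsulfonyl)-1,3,2-diazaborolidine which selects the same enolate face, with a tertiary amine in CH2Cl2 from −78 °C to rt, using the amine/solvent pairing that places C4 cis to the O–B bond. This should give the silyl‑protected acid F2, and aqueous HCl in THF removes the silyl group and comes back to the route at 10.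

Step 12. Discrimination between the two secondary hydroxyls may be poor, or the acyl group may migrate between them. The fallback sets out from 18 and moves the selective event to a desilylation. Both hydroxyls are silylated (TESOTf, 2,6-lutidine) to the bis(triethylsilyl) ether F3. The less hindered C6 silyl ether is solvolysed (PPTS, MeOH/CH2Cl2, 0 °C) to the C4 mono‑silyl ether F4, whose only free hydroxyl is acylated with 19 in pyridine to the silyl ester F5. HF·pyridine then frees the C4 hydroxyl and comes back to the route at 20.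

Step 14. Ketyl formation, loss of the β‑acyloxy group at the ketone stage or reduction of the aryl ester may compete with generation and addition of the alkylsamarium. The fallback sets out from 18 and closes the same bond before any ester is present, by a polar instead of a single‑electron pathway. The C6 hydroxyl is silylated selectively (TESCl, imidazole, −30 °C) to the C6 silyl ether F6, and Dess–Martin oxidation gives the silyloxy iodo ketone F7. Lithium–iodine exchange (t-BuLi, pentane/Et2O, −100 °C) with intramolecular addition of the alkyllithium to the hindered ketone should give the bicyclic silyl ether F8. TBAF frees the diol F9, and 19 in pyridine acylates only its secondary C6 hydroxyl, coming back to the route at 23.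

Further compounds
F1 | step 5 | (2Z)-3-methylhexa-2,5-dien-1-yl (3S)-4-methyl-3-(triethylsilyloxy)pentanoate | CC(C)[C@@H](O[Si](CC)(CC)CC)CC(=O)OC/C=C(\CC=C)C
F2 | step 5 | (2R,3S)-3-ethenyl-3-methyl-2-[(1R)-2-methyl-1-(triethylsilyloxy)propyl]hex-5-enoic acid | CC(C)[C@@H](O[Si](CC)(CC)CC)[C@H](C(=O)O)[C@@](C)(CC=C)C=C
F3 | step 12 | bis(triethylsilyl) ether of 18 (C4–O and C6–O silylated) | CC(C)[C@@H](O[Si](CC)(CC)CC)[C@@H]1[C@H](O[Si](CC)(CC)CC)CC(C)=CC[C@@]1(C)CCI
F4 | step 12 | C4 triethylsilyl ether of 18 (C6–OH free) | CC(C)[C@@H](O[Si](CC)(CC)CC)[C@@H]1[C@H](O)CC(C)=CC[C@@]1(C)CCI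
F5 | step 12 | C4 triethylsilyl ether of 20 | CC(C)[C@@H](O[Si](CC)(CC)CC)[C@@H]1[C@H](OC(=O)c2ccc(OC(C)=O)cc2)CC(C)=CC[C@@]1(C)CCI
F6 | step 14 | C6 triethylsilyl ether of 18 (C4–OH free) | CC(C)[C@@H](O)[C@@H]1[C@H](O[Si](CC)(CC)CC)CC(C)=CC[C@@]1(C)CCI
F7 | step 14 | (2S,3S,7R)-3-(2-iodoethyl)-3,6-dimethyl-2-(2-methylpropanoyl)-7-(triethylsilyloxy)cyclohept-5-ene, the C6 silyl ether analogue of 21 | CC(C)C(=O)[C@@H]1[C@H](O[Si](CC)(CC)CC)CC(C)=CC[C@@]1(C)CCI
F8 | step 14 | (3R,3aS,4R,8aR)-6,8a-dimethyl-3-(propan-2-yl)-4-(triethylsilyloxy)-1,2,3,3a,4,5,8,8a-octahydroazulen-3-ol | CC(C)[C@]1(O)CC[C@]2(C)CC=C(C)C[C@@H](O[Si](CC)(CC)CC)[C@H]21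
F9 | step 14 | (3R,3aS,4R,8aR)-6,8a-dimethyl-3-(propan-2-yl)-1,2,3,3a,4,5,8,8a-octahydroazulene-3,4-diol | CC(C)[C@]1(O)CC[C@]2(C)CC=C(C)C[C@@H](O)[C@H]21
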